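**Plan**

- Retrosynthetic cuts, in order: the 19 O-benzyl bonds; the interflavan bond C4(top unit)–C8(middle unit); the middle 3-O-galloyl ester; then, in one stroke, O1–C8a and C4–C4a of the middle unit. This last cut takes ring C of the middle unit apart into 3,5-bis(benzyloxy)benzyne and a C2–C3–C4 epoxy alkoxide that is already bonded through C4 to C8 of the catechin (bottom) unit. The epoxy alcohol goes back through a chalcone to 8-formylcatechin and an acetophenone.
- Forward order: (+)-catechin is benzylated, brominated and formylated at C8, condensed to the chalcone, epoxidised and reduced. The aryne annulation then builds ring C, together with ring A, of the middle unit on the bottom unit. Galloylation, C8-selective coupling with a 4-activated epicatechin gallate (top unit) and one hydrogenolysis finish the route.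
- Stereochemistry: the bottom and top units come from (+)-catechin and (−)-epicatechin. Middle C3 and C4 come from the poly-L-leucine-controlled epoxidation, C4 with inversion in the annulation. Middle C2 comes from a catalyst-controlled ketone reduction and is kept because the aryl–O bond, not the C2–O bond, is formed. Top C4 is set by attack anti to the 3-O-galloyl group.
- Enabling feature: ring A of the middle unit is 5,7-dioxygenated, so it is the 1,2-adduct of a 3,5-dioxygenated benzyne whose C3 oxygen sends the oxygen nucleophile to C8a and leaves the carbanion at C4a. C4 is benzylic to the electron-rich ring A of the bottom unit (its C8), so a C3–C4 epoxide is opened at C4.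

Key step: step 11

Remark: compounds 9, 13 and 26 are benzyl-protected building blocks taken as purchased; every hydroxyl that must end free travels as a benzyl ether so that one hydrogenolysis ends the route.

**Route**

Step 1
Reactants: 1 (+)-catechin
Product: 2 5,7,3',4'-tetra-O-benzyl-(+)-catechin
Conditions: BnBr, K2CO3, DMF, 0 °C → rt
Reagents that add atoms: benzyl bromide BrCc1ccccc1
Why: Williamson etherification in which K2CO3 ionises only the four phenols, so the secondary 3-OH stays free and no stereocentre is touched.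

Step 2
Reactants: 2 5,7,3',4'-tetra-O-benzyl-(+)-catechin
Product: 4 3,5,7,3',4'-penta-O-benzyl-(+)-catechin, via sodium alkoxide 3 (not isolated)
Conditions: NaH, DMF, 0 °C; BnBr, Bu4NI (cat.), rt
Reagents that add atoms: benzyl bromide BrCc1ccccc1
Why: Williamson etherification of the secondary alkoxide masks the catechin 3-OH against the later alkoxide, aryne and acylation steps in a form that the final hydrogenolysis removes.

Step 3
Reactants: 4 3,5,7,3',4'-penta-O-benzyl-(+)-catechin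
Product: 5 8-bromo-3,5,7,3',4'-penta-O-benzyl-(+)-catechin
Conditions: NBS, CH2Cl2, −78 °C → rt
Reagents that add atoms: N-bromosuccinimide O=C1CCC(=O)N1Br
Why: electrophilic aromatic bromination goes to C8, the most nucleophilic position of ring A in 3-O-protected benzylated flavan-3-ols.

Step 4
Reactants: 5 8-bromo-3,5,7,3',4'-penta-O-benzyl-(+)-catechin
Product: 8 8-formyl-3,5,7,3',4'-penta-O-benzyl-(+)-catechin, via aryllithium 6 (not isolated), via lithium hemiaminal alkoxide 7 (not isolated)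
Conditions: n-BuLi, THF, −78 °C; DMF, −78 → 0 °C; H2O
Reagents that add atoms: N,N-dimethylformamide CN(C)C=O
Why: bromine–lithium exchange followed by formylation with DMF (Bouveault aldehyde synthesis) is fast at −78 °C, where the benzyl ethers are not metalated.

Step 5
Reactants: 8 8-formyl-3,5,7,3',4'-penta-O-benzyl-(+)-catechin; 9 3',4'-bis(benzyloxy)acetophenone
Product: 10 (E)-1-[3,4-bis(benzyloxy)phenyl]-3-[3,5,7,3',4'-penta-O-benzyl-(+)-catechin-8-yl]prop-2-en-1-one
Conditions: KOH, EtOH/THF, rt → 50 °C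
Reagents that add atoms: none
Why: Claisen–Schmidt condensation of a non-enolisable 2,4,6-trialkoxybenzaldehyde with a methyl ketone should give the (E)-enone by E1cB dehydration under thermodynamic control.

Step 6
Reactants: 10 (E)-1-[3,4-bis(benzyloxy)phenyl]-3-[3,5,7,3',4'-penta-O-benzyl-(+)-catechin-8-yl]prop-2-en-1-one
Product: 11 (2R,3S)-2,3-epoxy-1-[3,4-bis(benzyloxy)phenyl]-3-[3,5,7,3',4'-penta-O-benzyl-(+)-catechin-8-yl]propan-1-one
Conditions: poly-L-leucine, urea–H2O2, DBU, THF, rt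
Reagents that add atoms: hydrogen peroxide (as its urea adduct) OO
Why: Juliá–Colonna asymmetric nucleophilic epoxidation of a chalcone, in which the poly-L-leucine helix selects the enone face that leads to the trans-(2R,3S)-epoxide while the remote catechin stereocentres exert no control and the basic medium spares the acid-labile epoxide.

Step 7
Reactants: 11 (2R,3S)-2,3-epoxy-1-[3,4-bis(benzyloxy)phenyl]-3-[3,5,7,3',4'-penta-O-benzyl-(+)-catechin-8-yl]propan-1-one
Product: 12 (R)-[3,4-bis(benzyloxy)phenyl]{(2S,3S)-3-[3,5,7,3',4'-penta-O-benzyl-(+)-catechin-8-yl]oxiran-2-yl}methanol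
Conditions: RuCl[(S,S)-TsDPEN](p-cymene) (cat.), HCO2H/Et3N (2:5), CH2Cl2, rt; filtration through basic alumina
Reagents that add atoms: none
Why: Noyori–Ikariya asymmetric transfer hydrogenation of an aryl ketone is catalyst-controlled, so the (S,S)-complex, which gives (S)-1-arylethanols, should give the (R)-carbinol here (the CIP priorities of aryl and alkyl are exchanged), that is the epimer opposite to the one from chelation control, under base-buffered conditions that leave the epoxide closed.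

Step 8
Reactants: 13 3,5-bis(benzyloxy)phenol
Product: 14 3,5-bis(benzyloxy)phenyl N-isopropylcarbamate
Conditions: i-PrNCO, Et3N (cat.), CH2Cl2, rt
Reagents that add atoms: isopropyl isocyanate CC(C)N=C=O
Why: base-catalysed addition of the phenol to the isocyanate installs a carbamate that directs ortho-metalation and can later be removed under mild base.

Step 9
Reactants: 14 3,5-bis(benzyloxy)phenyl N-isopropylcarbamate
Product: 18 3,5-bis(benzyloxy)-2-(trimethylsilyl)phenyl N-isopropylcarbamate, via N-silyl carbamate 15 (not isolated), via aryllithium 16 (not isolated), via N-silyl C-silyl carbamate 17 (not isolated)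
Conditions: TBSOTf, TMEDA, Et2O, 0 °C → rt; n-BuLi (2 equiv), TMEDA, −78 °C; Me3SiCl, −78 °C → rt; aq NaHSO4
Reagents that add atoms: chlorotrimethylsilane C[Si](C)(C)Cl
Why: directed ortho-metalation of the carbamate, masked in the flask as its N-silyl derivative, occurs at C2 where the carbamate and a benzyloxy group cooperate, and the aryllithium is silylated by Me3SiCl.

Step 10
Reactants: 18 3,5-bis(benzyloxy)-2-(trimethylsilyl)phenyl N-isopropylcarbamate
Product: 20 3,5-bis(benzyloxy)-2-(trimethylsilyl)phenyl trifluoromethanesulfonate, via silylphenol 19 (not isolated)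
Conditions: DBU, Et2NH, MeCN, 40 °C; PhNTf2, rt
Reagents that add atoms: N-phenylbis(trifluoromethanesulfonimide) O=S(=O)(N(c1ccccc1)S(=O)(=O)C(F)(F)F)C(F)(F)F
Why: E1cB cleavage of the N-monosubstituted carbamate (the isocyanate is trapped by Et2NH) frees the phenoxide, which is triflated in the same flask to the ortho-silylaryl triflate aryne precursor.

Step 11
Reactants: 12 (R)-[3,4-bis(benzyloxy)phenyl]{(2S,3S)-3-[3,5,7,3',4'-penta-O-benzyl-(+)-catechin-8-yl]oxiran-2-yl}methanol; 20 3,5-bis(benzyloxy)-2-(trimethylsilyl)phenyl trifluoromethanesulfonate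
Product: 25 5,7,3',4'-tetra-O-benzyl-(−)-epicatechin-(4β→8)-3,5,7,3',4'-penta-O-benzyl-(+)-catechin, via potassium alkoxide 21 (not isolated), via 3,5-bis(benzyloxy)benzyne 22 (not isolated), via arylpotassium 23 (not isolated), via potassium flavan-3-olate 24 (not isolated)
Conditions: KH, THF, −20 °C; then 20 (1.3 equiv), KF, 18-crown-6, THF, −20 °C → rt; H2O
Reagents that add atoms: none
Why: Proposed new method: fluoride-induced 1,2-elimination of 20 gives benzyne 22, the alkoxide oxygen of 21 adds to the aryne carbon meta to the neighbouring benzyloxy group (the future C8a), and the carbanion thus placed at C4a opens the trans-epoxide at C4 by backside attack, so that O1–C8a and C4a–C4 arise in one aryne 1,2-difunctionalisation. The closest known reaction types are the insertion of arynes into the C–O bond of epoxides and the tandem O-arylation and aryl-anion trapping of arynes by salicylates or 2-hydroxychalcones (xanthone and xanthene annulations). Ring C closes in the 6-endo-tet mode at the epoxide, which should be preferred to 5-exo attack at C3 because the C4–O bond is benzylic to the 2,4,6-trioxygenated ring A of the catechin unit and therefore strongly polarised. C2 keeps the (R) configuration of the carbinol because its C–O bond is never broken, C3 keeps the configuration of the epoxide, and C4 is set by inversion, which turns the trans-epoxide into the 2,3-cis-3,4-trans (4β) arrangement. The step needs regioselective addition to the aryne, secured by the inductive (distortion) effect of the C3 benzyloxy group of 22, and an aryl anion that is not protonated before it cyclises, secured by deprotonation with KH (H2 is the only by-product) in an aprotic medium.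

Step 12
Reactants: 25 5,7,3',4'-tetra-O-benzyl-(−)-epicatechin-(4β→8)-3,5,7,3',4'-penta-O-benzyl-(+)-catechin; 26 3,4,5-tris(benzyloxy)benzoic acid
Product: 27 3-O-[3,4,5-tris(benzyloxy)benzoyl]-5,7,3',4'-tetra-O-benzyl-(−)-epicatechin-(4β→8)-3,5,7,3',4'-penta-O-benzyl-(+)-catechin
Conditions: DCC, DMAP, CH2Cl2, rt
Reagents that add atoms: none
Why: Steglich esterification acylates the only free hydroxyl (the axial 3-OH of the new epicatechin unit) under neutral conditions that leave the acid-labile interflavan bond intact.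

Step 13
Reactants: 28 (−)-epicatechin
Product: 29 5,7,3',4'-tetra-O-benzyl-(−)-epicatechin
Conditions: BnBr, K2CO3, DMF, 0 °C → rt
Reagents that add atoms: benzyl bromide BrCc1ccccc1
Why: Williamson etherification of the four phenols only, as in step 1.

Step 14
Reactants: 29 5,7,3',4'-tetra-O-benzyl-(−)-epicatechin
Product: 30 4β-(2-ethoxyethoxy)-5,7,3',4'-tetra-O-benzyl-(−)-epicatechin
Conditions: DDQ, 2-ethoxyethanol, CH2Cl2, rt
Reagents that add atoms: 2-ethoxyethanol CCOCCO
Why: DDQ oxidation (hydride abstraction) at the doubly activated benzylic C4 gives a flavan-4-yl cation that the alcohol captures trans to the 3-OH, installing the C4 leaving group.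

Step 15
Reactants: 30 4β-(2-ethoxyethoxy)-5,7,3',4'-tetra-O-benzyl-(−)-epicatechin; 26 3,4,5-tris(benzyloxy)benzoic acid
Product: 31 3-O-[3,4,5-tris(benzyloxy)benzoyl]-4β-(2-ethoxyethoxy)-5,7,3',4'-tetra-O-benzyl-(−)-epicatechin
Conditions: DCC, DMAP, CH2Cl2, rt
Reagents that add atoms: none
Why: Steglich esterification of the 3-OH is neutral and so tolerates the acid-labile 4-alkoxy group.

Step 16
Reactants: 27 3-O-[3,4,5-tris(benzyloxy)benzoyl]-5,7,3',4'-tetra-O-benzyl-(−)-epicatechin-(4β→8)-3,5,7,3',4'-penta-O-benzyl-(+)-catechin; 31 3-O-[3,4,5-tris(benzyloxy)benzoyl]-4β-(2-ethoxyethoxy)-5,7,3',4'-tetra-O-benzyl-(−)-epicatechin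
Product: 32 nonadeca-O-benzyl derivative of (−)-epicatechin 3-O-gallate-(4β→8)-(−)-epicatechin 3-O-gallate-(4β→8)-(+)-catechin
Conditions: Me3SiOTf (cat.), CH2Cl2, −78 → −40 °C; 27 in slight excess
Reagents that add atoms: none
Why: Lewis-acid-promoted Friedel–Crafts-type interflavan coupling, in which the flavan-4-yl cation from 31 is attacked by C8 of the upper unit of 27 (the most nucleophilic free position of a benzylated dimer) on the face anti to the 3-O-galloyl and 2-aryl groups, which sets the new C4 as 4β.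

Step 17
Reactants: 32 nonadeca-O-benzyl derivative of (−)-epicatechin 3-O-gallate-(4β→8)-(−)-epicatechin 3-O-gallate-(4β→8)-(+)-catechin
Product: 33 (−)-epicatechin 3-O-gallate-(4β→8)-(−)-epicatechin 3-O-gallate-(4β→8)-(+)-catechin (target)
Conditions: H2 (1 atm), Pd(OH)2/C, THF/MeOH/H2O, rt
Reagents that add atoms: none
Why: catalytic hydrogenolysis should cleave all nineteen benzyl ethers while the gallate esters, the interflavan bonds and every stereocentre remain untouched.

**Compound list**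

1 | (+)-catechin, (2R,3S) | Oc1cc(O)c2c(c1)O[C@H](c1ccc(O)c(O)c1)[C@@H](O)C2 | starting material
2 | 5,7,3',4'-tetra-O-benzyl-(+)-catechin | c1c(OCc9ccccc9)cc(OCc9ccccc9)c2c1O[C@H](c1ccc(OCc9ccccc9)c(OCc9ccccc9)c1)[C@@H](O)C2 | intermediate
3 | sodium 3-alkoxide of 2 | [Na+].[O-][C@H]1Cc2c(OCc9ccccc9)cc(OCc9ccccc9)cc2O[C@@H]1c1ccc(OCc9ccccc9)c(OCc9ccccc9)c1 | intermediate
4 | 3,5,7,3',4'-penta-O-benzyl-(+)-catechin | c1c(OCc9ccccc9)cc(OCc9ccccc9)c2c1O[C@H](c1ccc(OCc9ccccc9)c(OCc9ccccc9)c1)[C@@H](OCc9ccccc9)C2 | intermediate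
5 | 8-bromo-3,5,7,3',4'-penta-O-benzyl-(+)-catechin | Brc1c(OCc9ccccc9)cc(OCc9ccccc9)c2c1O[C@H](c1ccc(OCc9ccccc9)c(OCc9ccccc9)c1)[C@@H](OCc9ccccc9)C2 | intermediate
6 | 8-lithio-3,5,7,3',4'-penta-O-benzyl-(+)-catechin | [Li]c1c(OCc9ccccc9)cc(OCc9ccccc9)c2c1O[C@H](c1ccc(OCc9ccccc9)c(OCc9ccccc9)c1)[C@@H](OCc9ccccc9)C2 | intermediate
7 | lithium hemiaminal alkoxide from 6 and DMF (new carbon of undefined configuration) | [Li]OC(N(C)C)c1c(OCc9ccccc9)cc(OCc9ccccc9)c2c1O[C@H](c1ccc(OCc9ccccc9)c(OCc9ccccc9)c1)[C@@H](OCc9ccccc9)C2 | intermediate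
8 | 8-formyl-3,5,7,3',4'-penta-O-benzyl-(+)-catechin | O=Cc1c(OCc9ccccc9)cc(OCc9ccccc9)c2c1O[C@H](c1ccc(OCc9ccccc9)c(OCc9ccccc9)c1)[C@@H](OCc9ccccc9)C2 | intermediate
9 | 3',4'-bis(benzyloxy)acetophenone | CC(=O)c1ccc(OCc9ccccc9)c(OCc9ccccc9)c1 | starting material
10 | (E)-1-[3,4-bis(benzyloxy)phenyl]-3-[3,5,7,3',4'-penta-O-benzyl-(+)-catechin-8-yl]prop-2-en-1-one | O=C(/C=C/c1c(OCc9ccccc9)cc(OCc9ccccc9)c2c1O[C@H](c1ccc(OCc9ccccc9)c(OCc9ccccc9)c1)[C@@H](OCc9ccccc9)C2)c1ccc(OCc9ccccc9)c(OCc9ccccc9)c1 | intermediate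
11 | (2R,3S)-2,3-epoxy-1-[3,4-bis(benzyloxy)phenyl]-3-[3,5,7,3',4'-penta-O-benzyl-(+)-catechin-8-yl]propan-1-one (trans-epoxide) | O=C([C@@H]1O[C@H]1c1c(OCc9ccccc9)cc(OCc9ccccc9)c2c1O[C@H](c1ccc(OCc9ccccc9)c(OCc9ccccc9)c1)[C@@H](OCc9ccccc9)C2)c1ccc(OCc9ccccc9)c(OCc9ccccc9)c1 | intermediate
12 | (R)-[3,4-bis(benzyloxy)phenyl]{(2S,3S)-3-[3,5,7,3',4'-penta-O-benzyl-(+)-catechin-8-yl]oxiran-2-yl}methanol | O[C@@H]([C@@H]1O[C@H]1c1c(OCc9ccccc9)cc(OCc9ccccc9)c2c1O[C@H](c1ccc(OCc9ccccc9)c(OCc9ccccc9)c1)[C@@H](OCc9ccccc9)C2)c1ccc(OCc9ccccc9)c(OCc9ccccc9)c1 | intermediate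
13 | 3,5-bis(benzyloxy)phenol | Oc1cc(OCc9ccccc9)cc(OCc9ccccc9)c1 | starting material
14 | 3,5-bis(benzyloxy)phenyl N-isopropylcarbamate | CC(C)NC(=O)Oc1cc(OCc9ccccc9)cc(OCc9ccccc9)c1 | intermediate
15 | 3,5-bis(benzyloxy)phenyl N-(tert-butyldimethylsilyl)-N-isopropylcarbamate | CC(C)N([Si](C)(C)C(C)(C)C)C(=O)Oc1cc(OCc9ccccc9)cc(OCc9ccccc9)c1 | intermediate
16 | 2-lithio derivative of 15 | CC(C)N([Si](C)(C)C(C)(C)C)C(=O)Oc1cc(OCc9ccccc9)cc(OCc9ccccc9)c1[Li] | intermediate
17 | 2-(trimethylsilyl) derivative of 15 | CC(C)N([Si](C)(C)C(C)(C)C)C(=O)Oc1cc(OCc9ccccc9)cc(OCc9ccccc9)c1[Si](C)(C)C | intermediate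
18 | 3,5-bis(benzyloxy)-2-(trimethylsilyl)phenyl N-isopropylcarbamate | CC(C)NC(=O)Oc1cc(OCc9ccccc9)cc(OCc9ccccc9)c1[Si](C)(C)C | intermediate
19 | 3,5-bis(benzyloxy)-2-(trimethylsilyl)phenol | Oc1cc(OCc9ccccc9)cc(OCc9ccccc9)c1[Si](C)(C)C | intermediate
20 | 3,5-bis(benzyloxy)-2-(trimethylsilyl)phenyl trifluoromethanesulfonate | O=S(=O)(Oc1cc(OCc9ccccc9)cc(OCc9ccccc9)c1[Si](C)(C)C)C(F)(F)F | intermediate
21 | potassium alkoxide of 12 | [K+].[O-][C@@H]([C@@H]1O[C@H]1c1c(OCc9ccccc9)cc(OCc9ccccc9)c2c1O[C@H](c1ccc(OCc9ccccc9)c(OCc9ccccc9)c1)[C@@H](OCc9ccccc9)C2)c1ccc(OCc9ccccc9)c(OCc9ccccc9)c1 | intermediate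
22 | 3,5-bis(benzyloxy)benzyne | C1#CC(OCc9ccccc9)=CC(OCc9ccccc9)=C1 | intermediate
23 | arylpotassium: aryl ether of 12 with 3,5-bis(benzyloxy)phenyl, metalated at the ring carbon between the ether oxygen and a benzyloxy group | [K]c1c(OCc9ccccc9)cc(OCc9ccccc9)cc1O[C@@H]([C@@H]1O[C@H]1c1c(OCc9ccccc9)cc(OCc9ccccc9)c2c1O[C@H](c1ccc(OCc9ccccc9)c(OCc9ccccc9)c1)[C@@H](OCc9ccccc9)C2)c1ccc(OCc9ccccc9)c(OCc9ccccc9)c1 | intermediate
24 | potassium 3-alkoxide of 25 | [K+].[O-][C@@H]1[C@@H](c2c(OCc9ccccc9)cc(OCc9ccccc9)c3c2O[C@H](c2ccc(OCc9ccccc9)c(OCc9ccccc9)c2)[C@@H](OCc9ccccc9)C3)c2c(OCc9ccccc9)cc(OCc9ccccc9)cc2O[C@@H]1c1ccc(OCc9ccccc9)c(OCc9ccccc9)c1 | intermediate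
25 | 5,7,3',4'-tetra-O-benzyl-(−)-epicatechin-(4β→8)-3,5,7,3',4'-penta-O-benzyl-(+)-catechin (upper unit 2,3-cis-3,4-trans, free 3-OH) | O[C@@H]1[C@@H](c2c(OCc9ccccc9)cc(OCc9ccccc9)c3c2O[C@H](c2ccc(OCc9ccccc9)c(OCc9ccccc9)c2)[C@@H](OCc9ccccc9)C3)c2c(OCc9ccccc9)cc(OCc9ccccc9)cc2O[C@@H]1c1ccc(OCc9ccccc9)c(OCc9ccccc9)c1 | intermediate
26 | 3,4,5-tris(benzyloxy)benzoic acid | OC(=O)c1cc(OCc9ccccc9)c(OCc9ccccc9)c(OCc9ccccc9)c1 | starting material
27 | 3-O-[3,4,5-tris(benzyloxy)benzoyl] ester of 25 | O=C(O[C@@H]1[C@@H](c2c(OCc9ccccc9)cc(OCc9ccccc9)c3c2O[C@H](c2ccc(OCc9ccccc9)c(OCc9ccccc9)c2)[C@@H](OCc9ccccc9)C3)c2c(OCc9ccccc9)cc(OCc9ccccc9)cc2O[C@@H]1c1ccc(OCc9ccccc9)c(OCc9ccccc9)c1)c1cc(OCc9ccccc9)c(OCc9ccccc9)c(OCc9ccccc9)c1 | intermediate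
28 | (−)-epicatechin, (2R,3R) | Oc1cc(O)c2c(c1)O[C@H](c1ccc(O)c(O)c1)[C@H](O)C2 | starting material
29 | 5,7,3',4'-tetra-O-benzyl-(−)-epicatechin | c1c(OCc9ccccc9)cc(OCc9ccccc9)c2c1O[C@H](c1ccc(OCc9ccccc9)c(OCc9ccccc9)c1)[C@H](O)C2 | intermediate
30 | 4β-(2-ethoxyethoxy)-5,7,3',4'-tetra-O-benzyl-(−)-epicatechin (2,3-cis-3,4-trans) | CCOCCO[C@H]1c2c(OCc9ccccc9)cc(OCc9ccccc9)cc2O[C@H](c2ccc(OCc9ccccc9)c(OCc9ccccc9)c2)[C@@H]1O | intermediate
31 | 3-O-[3,4,5-tris(benzyloxy)benzoyl] ester of 30 | CCOCCO[C@H]1c2c(OCc9ccccc9)cc(OCc9ccccc9)cc2O[C@H](c2ccc(OCc9ccccc9)c(OCc9ccccc9)c2)[C@@H]1OC(=O)c1cc(OCc9ccccc9)c(OCc9ccccc9)c(OCc9ccccc9)c1 | intermediate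
32 | nonadeca-O-benzyl derivative of the target (all phenols, both galloyl groups and the catechin 3-OH benzylated) | O=C(O[C@@H]1[C@@H](c2c(OCc9ccccc9)cc(OCc9ccccc9)c3c2O[C@H](c2ccc(OCc9ccccc9)c(OCc9ccccc9)c2)[C@@H](OCc9ccccc9)C3)c2c(OCc9ccccc9)cc(OCc9ccccc9)c([C@H]3c4c(OCc9ccccc9)cc(OCc9ccccc9)cc4O[C@H](c4ccc(OCc9ccccc9)c(OCc9ccccc9)c4)[C@@H]3OC(=O)c3cc(OCc9ccccc9)c(OCc9ccccc9)c(OCc9ccccc9)c3)c2O[C@@H]1c1ccc(OCc9ccccc9)c(OCc9ccccc9)c1)c1cc(OCc9ccccc9)c(OCc9ccccc9)c(OCc9ccccc9)c1 | intermediate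
33 | (−)-epicatechin 3-O-gallate-(4β→8)-(−)-epicatechin 3-O-gallate-(4β→8)-(+)-catechin | O=C(O[C@@H]1[C@@H](c2c(O)cc(O)c3c2O[C@H](c2ccc(O)c(O)c2)[C@@H](O)C3)c2c(O)cc(O)c([C@H]3c4c(O)cc(O)cc4O[C@H](c4ccc(O)c(O)c4)[C@@H]3OC(=O)c3cc(O)c(O)c(O)c3)c2O[C@@H]1c1ccc(O)c(O)c1)c1cc(O)c(O)c(O)c1 | target

**Step count and risks**

Total step count: 17. Longest linear sequence: 11 steps (steps 1–7, 11, 12, 16, 17).

Steps most likely to fail:

1. Step 11 (proposed new method). Possible failures are protonation of the aryl anion before ring closure, 5-exo opening of the epoxide at C3, Payne migration of the epoxide within the alkoxide, and attack of the alkoxide at the sulfonyl group of the triflate. The fallback sets out from 12 and separates the two bond formations with known reaction types. Commercial 5-bromoresorcinol is benzylated (BnBr, K2CO3, DMF) to 1-bromo-3,5-bis(benzyloxy)benzene F1. Palladium-catalysed C–O cross-coupling of 12 with it (Pd2(dba)3, RockPhos, Cs2CO3, toluene, 90 °C) should give the 3,5-bis(benzyloxy)phenyl ether of 12 F2 with C2 untouched. A Lewis acid (BF3·OEt2 or Sc(OTf)3, CH2Cl2, −78 °C) should then trigger the 6-endo epoxide–arene Friedel–Crafts cyclisation at the benzylic C4 through the ring carbon ortho to the ether oxygen, with anti opening expected to give the 3,4-trans isomer. The fallback comes back to the route at 25.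

2. Step 7. The catalyst must override the substrate's intrinsic preference for the other carbinol epimer, so poor diastereoselectivity is possible, as is opening of the electron-rich epoxide by formic acid. The fallback sets out from 11. Chelation-controlled reduction (Zn(BH4)2, Et2O, −78 °C) should give the (S)-carbinol epimer of 12 F3. Mitsunobu inversion (4-nitrobenzoic acid, PPh3, DIAD, toluene, 0 °C) should give the (R)-4-nitrobenzoate of 12 F4, and methanolysis (K2CO3, MeOH, 0 °C) returns to the route at 12.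

3. Step 6. Conjugate addition of hydroperoxide to an enone whose β-aryl group is electron-rich and di-ortho-substituted may be slow, with low conversion or poor facial selectivity. The fallback sets out from 8 and forms the epoxide from the aldehyde instead of the alkene. Ketone 9 is α-chlorinated (LiHMDS, Me3SiCl; then NCS) to 2-chloro-1-[3,4-bis(benzyloxy)phenyl]ethanone F5. An asymmetric Darzens condensation of 8 with F5 under chiral phase-transfer catalysis (cinchona-derived quaternary ammonium bromide of the pseudo-enantiomeric series that leads to the (2R,3S)-epoxide, LiOH·H2O, Bu2O, 4 °C) should give the trans-epoxy ketone and returns to the route at 11.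

**Further compounds**

F1 | step 11 | 1-bromo-3,5-bis(benzyloxy)benzene | Brc1cc(OCc9ccccc9)cc(OCc9ccccc9)c1
F2 | step 11 | 3,5-bis(benzyloxy)phenyl ether of 12 | c1c(OCc9ccccc9)cc(OCc9ccccc9)cc1O[C@@H]([C@@H]1O[C@H]1c1c(OCc9ccccc9)cc(OCc9ccccc9)c2c1O[C@H](c1ccc(OCc9ccccc9)c(OCc9ccccc9)c1)[C@@H](OCc9ccccc9)C2)c1ccc(OCc9ccccc9)c(OCc9ccccc9)c1
F3 | step 7 | (S)-carbinol epimer of 12 | O[C@H]([C@@H]1O[C@H]1c1c(OCc9ccccc9)cc(OCc9ccccc9)c2c1O[C@H](c1ccc(OCc9ccccc9)c(OCc9ccccc9)c1)[C@@H](OCc9ccccc9)C2)c1ccc(OCc9ccccc9)c(OCc9ccccc9)c1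
F4 | step 7 | (R)-4-nitrobenzoate of 12 | O=C(O[C@@H]([C@@H]1O[C@H]1c1c(OCc9ccccc9)cc(OCc9ccccc9)c2c1O[C@H](c1ccc(OCc9ccccc9)c(OCc9ccccc9)c1)[C@@H](OCc9ccccc9)C2)c1ccc(OCc9ccccc9)c(OCc9ccccc9)c1)c1ccc(cc1)[N+](=O)[O-]
F5 | step 6 | 2-chloro-1-[3,4-bis(benzyloxy)phenyl]ethanone | O=C(CCl)c1ccc(OCc9ccccc9)c(OCc9ccccc9)c1
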